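**Retrosynthetic overview**
- Target ⇒ its tris(triethylsilyl) ether; the C7=C8 alkene comes from an aldol condensation between a 2‑bromo‑4‑silyloxy‑cyclopentenone (C8 enolate) and a C1–C7 aldehyde.
- Key step: the C12–O bond. Water adds to the side‑chain‑bearing carbon of a 2,3,5‑trisubstituted furan in an enantioselective oxa‑Piancatelli rearrangement, which converts the furan into the cyclopentenone (the only carbocycle, formed once) and sets C12.
- The furan comes from 3‑bromofuran (C2 hydroxymethylation, C5 alkylation) and (2Z,5Z)‑1‑bromoocta‑2,5‑diene; the bromine at C10 is carried in from the start.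
- The aldehyde comes from 2‑deoxy‑L‑ribose (Wittig, hydrogenation, silylation, selective Swern); C5 and C6 are taken from the sugar.

Assumptions: prostanoid numbering is used for atoms (C1 = ester carbon, C8–C12 = ring, C13–C20 = octadienyl chain); the catalyst in step 6 is used as the enantiomer that gives the (4S) enone, with the sense of induction to be established on the first run; 2‑deoxy‑L‑ribose is drawn as its open‑chain aldehyde.

**Step 1**
Reactants: 1 1-bromopent-2-yne; 2 prop-2-yn-1-ol
Product: 3 octa-2,5-diyn-1-ol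
Conditions: CuI (cat.), NaI (cat.), K2CO3, DMF, rt
Reagents that add atoms: none
Why: Copper‑acetylide substitution of a propargylic bromide (sp–sp3 coupling) gives the skipped diyne without protecting the alcohol.

**Step 2**
Reactants: 3 octa-2,5-diyn-1-ol
Product: 4 (2Z,5Z)-octa-2,5-dien-1-ol
Conditions: H2 (1 atm), Ni(OAc)2·4H2O, NaBH4, ethylenediamine, EtOH, rt
Reagents that add atoms: none
Why: Syn semi‑hydrogenation on the nickel boride catalyst made in situ stops at the alkene and sets both Z double bonds (C14=C15 and C17=C18).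

**Step 3**
Reactants: 4 (2Z,5Z)-octa-2,5-dien-1-ol
Product: 5 (2Z,5Z)-1-bromoocta-2,5-diene
Conditions: CBr4, PPh3, CH2Cl2, 0 °C
Reagents that add atoms: carbon tetrabromide BrC(Br)(Br)Br
Why: Appel bromination of the primary allylic alcohol is an SN2 process at low temperature, without allylic shift or loss of Z geometry.

**Step 4**
Reactants: 6 3-bromofuran
Product: 8 (3-bromofuran-2-yl)methanol, via 3-bromo-2-lithiofuran 7 (not isolated)
Conditions: LDA, THF, −78 °C; (CH2O)n, −78 °C to rt; H2O
Reagents that add atoms: formaldehyde (used as paraformaldehyde) C=O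
Why: Directed deprotonation by the amide base occurs at C2 between oxygen and bromine (no bromine–lithium exchange), and the furyllithium undergoes 1,2‑addition to formaldehyde.

**Step 5**
Reactants: 8 (3-bromofuran-2-yl)methanol; 5 (2Z,5Z)-1-bromoocta-2,5-diene
Product: 10 {3-bromo-5-[(2Z,5Z)-octa-2,5-dien-1-yl]furan-2-yl}methanol, via dilithio species 9 (not isolated)
Conditions: LDA (2.3 equiv), THF, −78 °C; then 5, −78 to −20 °C; H2O
Reagents that add atoms: none
Why: After alkoxide formation LDA removes the remaining α‑proton (C5), and the hard furyllithium alkylates the primary allylic bromide by direct SN2 (no copper, hence no SN2′ shift), keeping both Z alkenes and the ring bromine.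

**Step 6**
Reactants: 10 {3-bromo-5-[(2Z,5Z)-octa-2,5-dien-1-yl]furan-2-yl}methanol
Product: 13 (4S)-2-bromo-4-hydroxy-4-[(2Z,5Z)-octa-2,5-dien-1-yl]cyclopent-2-en-1-one, via hemiketal 11 (not isolated), via hydroxypentadienyl cation 12 (not isolated)
Conditions: IDPi (imidodiphosphorimidate with 3,3′-bis[3,5-bis(trifluoromethyl)phenyl]-BINOL units and N-triflyl groups, 5 mol%, its enantiomer chosen for (4S)-13), H2O (5 equiv), CHCl3, 40 °C
Reagents that add atoms: water O
Why: Proposed new method: the confined chiral Brønsted acid ionises the furfuryl alcohol, water adds to the furan carbon that carries the octadienyl chain (this is the new C12–O bond), the hemiketal opens to a hydroxypentadienyl cation that stays ion‑paired and doubly hydrogen‑bonded to the chiral anion, and the anion dictates the sense of the 4π conrotatory closure, which sets C12 (S in this fragment, R in the target) and leaves bromine α to the new ketone; the closest known reactions are the racemic oxa‑Piancatelli rearrangement of 5‑methylfurfuryl alcohols, the chiral‑phosphoric‑acid aza‑Piancatelli rearrangement and IDPi‑catalysed Nazarov cyclisations.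

**Step 7**
Reactants: 13 (4S)-2-bromo-4-hydroxy-4-[(2Z,5Z)-octa-2,5-dien-1-yl]cyclopent-2-en-1-one
Product: 14 (4S)-2-bromo-4-[(2Z,5Z)-octa-2,5-dien-1-yl]-4-(triethylsilyloxy)cyclopent-2-en-1-one
Conditions: TESOTf, 2,6-lutidine, CH2Cl2, −78 to 0 °C
Reagents that add atoms: triethylsilyl trifluoromethanesulfonate CC[Si](CC)(CC)OS(=O)(=O)C(F)(F)F
Why: Silylation of the tertiary alcohol with the silyl triflate blocks base‑induced retro‑aldol ring opening (which would racemise C12) and adds bulk at C12 that steers the alkene geometry in step 12.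

**Step 8**
Reactants: 15 2-deoxy-L-ribose; 16 methyl (triphenylphosphoranylidene)acetate
Product: 17 methyl (2E,5R,6S)-5,6,7-trihydroxyhept-2-enoate
Conditions: THF, 65 °C
Reagents that add atoms: none
Why: Wittig olefination of the open‑chain aldehyde form of the lactol with a stabilised ylide gives the E enoate, and the two sugar carbinol centres (future C5 and C6) are not touched.

**Step 9**
Reactants: 17 methyl (2E,5R,6S)-5,6,7-trihydroxyhept-2-enoate
Product: 18 methyl (5R,6S)-5,6,7-trihydroxyheptanoate
Conditions: H2 (1 atm), Pd/C, MeOH, rt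
Reagents that add atoms: none
Why: Catalytic hydrogenation saturates the conjugated alkene and nothing else.

**Step 10**
Reactants: 18 methyl (5R,6S)-5,6,7-trihydroxyheptanoate
Product: 19 methyl (5R,6S)-5,6,7-tris(triethylsilyloxy)heptanoate
Conditions: TESCl, imidazole, DMF, 0 °C to rt
Reagents that add atoms: chlorotriethylsilane CC[Si](Cl)(CC)CC
Why: Exhaustive silylation protects the diol and prevents δ‑lactone formation from the 5‑hydroxy ester.

**Step 11**
Reactants: 19 methyl (5R,6S)-5,6,7-tris(triethylsilyloxy)heptanoate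
Product: 20 methyl (5R,6R)-7-oxo-5,6-bis(triethylsilyloxy)heptanoate
Conditions: (COCl)2, DMSO, CH2Cl2, −78 to −30 °C; Et3N, −78 °C to rt
Reagents that add atoms: none
Why: Under Swern conditions only the unhindered primary triethylsilyl ether is cleaved and oxidised (selective oxidative desilylation), giving the aldehyde directly; the 6R label reflects a priority change, not inversion.

**Step 12**
Reactants: 14 (4S)-2-bromo-4-[(2Z,5Z)-octa-2,5-dien-1-yl]-4-(triethylsilyloxy)cyclopent-2-en-1-one; 20 methyl (5R,6R)-7-oxo-5,6-bis(triethylsilyloxy)heptanoate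
Product: 24 methyl (5R,6S,7Z)-7-[(2R)-4-bromo-2-[(2Z,5Z)-octa-2,5-dien-1-yl]-5-oxo-2-(triethylsilyloxy)cyclopent-3-en-1-ylidene]-5,6-bis(triethylsilyloxy)heptanoate, via lithium enolate 21 (not isolated), via lithium aldolate 22 (not isolated), via mesylate 23 (not isolated)
Conditions: LDA, THF, −78 °C; then 20, −78 °C; MsCl, −78 to 0 °C; DBU, 0 °C, 30 min
Reagents that add atoms: none
Why: Directed aldol addition of the only possible enolate (C8) is followed by mesylation and E1cB elimination, in which the C6 substituent turns away from the fully substituted C12 silyloxy centre toward the carbonyl side, which should favour the 7Z alkene (isomers are separated on silica), while C5, C6 and C12 are untouched.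

**Step 13**
Reactants: 24 methyl (5R,6S,7Z)-7-[(2R)-4-bromo-2-[(2Z,5Z)-octa-2,5-dien-1-yl]-5-oxo-2-(triethylsilyloxy)cyclopent-3-en-1-ylidene]-5,6-bis(triethylsilyloxy)heptanoate
Product: 25 methyl (5R,6S,7Z)-7-[(2R)-4-bromo-2-hydroxy-2-[(2Z,5Z)-octa-2,5-dien-1-yl]-5-oxocyclopent-3-en-1-ylidene]-5,6-dihydroxyheptanoate
Conditions: HF·pyridine, pyridine, THF, 0 °C to rt
Reagents that add atoms: none
Why: Buffered fluoride desilylation removes all three triethylsilyl ethers under mildly acidic conditions that spare the bromodienone, the skipped diene and the methyl ester, and C12 cannot ionise because its cation would be a cyclopentadienyl‑type cation.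

**Compound list**
1 | 1-bromopent-2-yne | CCC#CCBr | starting material
2 | prop-2-yn-1-ol | C#CCO | starting material
3 | octa-2,5-diyn-1-ol | CCC#CCC#CCO | intermediate
4 | (2Z,5Z)-octa-2,5-dien-1-ol | CC/C=C\C/C=C\CO | intermediate
5 | (2Z,5Z)-1-bromoocta-2,5-diene | CC/C=C\C/C=C\CBr | intermediate
6 | 3-bromofuran | Brc1ccoc1 | starting material
7 | 3-bromo-2-lithiofuran (not isolated) | [Li]c1occc1Br | intermediate
8 | (3-bromofuran-2-yl)methanol | OCc1occc1Br | intermediate
9 | lithium (3-bromo-5-lithiofuran-2-yl)methanolate (not isolated) | [Li]OCc1oc([Li])cc1Br | intermediate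
10 | {3-bromo-5-[(2Z,5Z)-octa-2,5-dien-1-yl]furan-2-yl}methanol | CC/C=C\C/C=C\Cc1cc(Br)c(CO)o1 | intermediate
11 | 4-bromo-5-methylidene-2-[(2Z,5Z)-octa-2,5-dien-1-yl]-2,5-dihydrofuran-2-ol (hemiketal; not isolated) | C=C1OC(O)(C/C=C\C/C=C\CC)C=C1Br | intermediate
12 | O-protonated (3E,7Z,10Z)-3-bromo-2-hydroxytrideca-1,3,7,10-tetraen-5-one (hydroxypentadienyl cation with C2 and C5 cis; not isolated) | C=C(O)/C(Br)=C\C(=[OH+])C/C=C\C/C=C\CC | intermediate
13 | (4S)-2-bromo-4-hydroxy-4-[(2Z,5Z)-octa-2,5-dien-1-yl]cyclopent-2-en-1-one | CC/C=C\C/C=C\C[C@@]1(O)C=C(Br)C(=O)C1 | intermediate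
14 | (4S)-2-bromo-4-[(2Z,5Z)-octa-2,5-dien-1-yl]-4-(triethylsilyloxy)cyclopent-2-en-1-one | CC/C=C\C/C=C\C[C@@]1(O[Si](CC)(CC)CC)C=C(Br)C(=O)C1 | intermediate
15 | 2-deoxy-L-ribose [(3R,4S)-3,4,5-trihydroxypentanal] | OC[C@H](O)[C@H](O)CC=O | starting material
16 | methyl (triphenylphosphoranylidene)acetate | COC(=O)C=P(c1ccccc1)(c1ccccc1)c1ccccc1 | starting material
17 | methyl (2E,5R,6S)-5,6,7-trihydroxyhept-2-enoate | OC[C@H](O)[C@H](O)C/C=C/C(=O)OC | intermediate
18 | methyl (5R,6S)-5,6,7-trihydroxyheptanoate | OC[C@H](O)[C@H](O)CCCC(=O)OC | intermediate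
19 | methyl (5R,6S)-5,6,7-tris(triethylsilyloxy)heptanoate | CC[Si](CC)(CC)OC[C@H](O[Si](CC)(CC)CC)[C@H](O[Si](CC)(CC)CC)CCCC(=O)OC | intermediate
20 | methyl (5R,6R)-7-oxo-5,6-bis(triethylsilyloxy)heptanoate | O=C[C@H](O[Si](CC)(CC)CC)[C@H](O[Si](CC)(CC)CC)CCCC(=O)OC | intermediate
21 | lithium enolate of 14 at C8/C9 (not isolated) | CC/C=C\C/C=C\C[C@@]1(O[Si](CC)(CC)CC)C=C(Br)C(O[Li])=C1 | intermediate
22 | lithium aldolate of 14 and 20 (C7 alkoxide; mixture at C7 and C8; not isolated) | CC/C=C\C/C=C\C[C@@]1(O[Si](CC)(CC)CC)C=C(Br)C(=O)C1C(O[Li])[C@H](O[Si](CC)(CC)CC)[C@H](O[Si](CC)(CC)CC)CCCC(=O)OC | intermediate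
23 | C7 methanesulfonate of the aldol (mixture at C7 and C8; not isolated) | CC/C=C\C/C=C\C[C@@]1(O[Si](CC)(CC)CC)C=C(Br)C(=O)C1C(OS(C)(=O)=O)[C@H](O[Si](CC)(CC)CC)[C@H](O[Si](CC)(CC)CC)CCCC(=O)OC | intermediate
24 | methyl (5R,6S,7Z)-7-[(2R)-4-bromo-2-[(2Z,5Z)-octa-2,5-dien-1-yl]-5-oxo-2-(triethylsilyloxy)cyclopent-3-en-1-ylidene]-5,6-bis(triethylsilyloxy)heptanoate | CC/C=C\C/C=C\C[C@@]1(O[Si](CC)(CC)CC)C=C(Br)C(=O)/C1=C\[C@H](O[Si](CC)(CC)CC)[C@H](O[Si](CC)(CC)CC)CCCC(=O)OC | intermediate
25 | methyl (5R,6S,7Z)-7-[(2R)-4-bromo-2-hydroxy-2-[(2Z,5Z)-octa-2,5-dien-1-yl]-5-oxocyclopent-3-en-1-ylidene]-5,6-dihydroxyheptanoate | CC/C=C\C/C=C\C[C@@]1(O)C=C(Br)C(=O)/C1=C\[C@H](O)[C@H](O)CCCC(=O)OC | target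

**Total step count:** 13
**Longest linear sequence:** 8 steps (1, 2, 3, 5, 6, 7, 12, 13)

**Steps most likely to fail**

Step 6 (the proposed asymmetric oxa‑Piancatelli). The primary, bromine‑deactivated carbinol may ionise slowly, water may erode the enantioselectivity, and cation 12 may tautomerise to the open ene‑dione and close the wrong way. The fallback sets out from 10 and comes back at 13. Compound 10 is rearranged without a chiral catalyst under the established conditions for 5‑alkylfurfuryl alcohols (ZnCl2, acetone–H2O, reflux) to racemic 2-bromo-4-hydroxy-4-[(2Z,5Z)-octa-2,5-dien-1-yl]cyclopent-2-en-1-one F1. The enantiomers are separated by preparative chiral SFC, and the (4S) enantiomer is 13.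

Step 12 (aldol condensation). The E/Z ratio at C7=C8 is not secured, and DBU may epimerise C6 or eliminate the C5 silyloxy group if left too long. The fallback sets out from 14 and 20 and comes back at 24. The condensation is run as written, and the 7E isomer methyl (5R,6S,7E)-7-[(2R)-4-bromo-2-[(2Z,5Z)-octa-2,5-dien-1-yl]-5-oxo-2-(triethylsilyloxy)cyclopent-3-en-1-ylidene]-5,6-bis(triethylsilyloxy)heptanoate F2 is isolated. F2 is irradiated (350 nm, benzene, Pyrex) to a photostationary E/Z mixture, the known behaviour of cross‑conjugated alkylidenecyclopentenones. Compound 24 is separated and F2 is recycled.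

Step 5 (C5 lithiation and alkylation). Lithiation may be incomplete, the bromine may migrate (halogen dance), or the allylic bromide may react by SN2′. The fallback sets out from 5 and comes back at 10. Purchased 2,3-dibromofuran F3, whose C5 proton is more acidic, is deprotonated with LDA (THF, −78 °C) and alkylated with 5 to give 2,3-dibromo-5-[(2Z,5Z)-octa-2,5-dien-1-yl]furan F4. Selective bromine–lithium exchange at the α‑bromine (n-BuLi, THF, −78 °C) and trapping with paraformaldehyde then give 10.

**Further compounds**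
F1 | step 6 | racemic 2-bromo-4-hydroxy-4-[(2Z,5Z)-octa-2,5-dien-1-yl]cyclopent-2-en-1-one | CC/C=C\C/C=C\CC1(O)C=C(Br)C(=O)C1
F2 | step 12 | methyl (5R,6S,7E)-7-[(2R)-4-bromo-2-[(2Z,5Z)-octa-2,5-dien-1-yl]-5-oxo-2-(triethylsilyloxy)cyclopent-3-en-1-ylidene]-5,6-bis(triethylsilyloxy)heptanoate | CC/C=C\C/C=C\C[C@@]1(O[Si](CC)(CC)CC)C=C(Br)C(=O)/C1=C/[C@H](O[Si](CC)(CC)CC)[C@H](O[Si](CC)(CC)CC)CCCC(=O)OC
F3 | step 5 | 2,3-dibromofuran (purchased) | Brc1occc1Br
F4 | step 5 | 2,3-dibromo-5-[(2Z,5Z)-octa-2,5-dien-1-yl]furan | CC/C=C\C/C=C\Cc1cc(Br)c(Br)o1
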